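Ring B (C5–C6–C7–C8–C9–C10, eudesmane numbering) is disconnected at C7–C8, the bond most remote from the ring fusion. Closure onto C5 or C10 would follow an axial trajectory and give a cis fusion, so C1′, C1, C10 and C5 are all set first on ring A. Ring-closing metathesis then joins two trans-diequatorial arms, allyl on C10 and 2-(methoxycarbonyl)allyl on C5, under neutral conditions that spare the epimerisable C5–H beside the C4 ketone. The step exploits C7 as the only branch point of ring B: its ester carbon (C11) and the C4 ketone later accept three methyl groups in one operation. The precursor is a monocyclic tetrasubstituted cyclohexanone.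

Key step: step 6

Remark on the chemistry: the terpene part carries eudesmane numbers (C1–C15) and the benzylic carbon is C1′; in this numbering the target is (1′S,1S,4R,5S,7S,10R), with a trans-decalin, axial C1 side chain, axial C4–OH and equatorial C7 side chain.
Remark on the chemistry: the enantiomer of the ferrocenyl diphosphine used in step 1 is the one that gives the (S)-lactone.

Step 1
Reactants: 1 5,7-dimethoxycoumarin; 2 isobutylmagnesium bromide
Product: 3 (4S)-5,7-dimethoxy-4-(2-methylpropyl)chroman-2-one
Conditions: 2 (1.5 equiv), CuBr·SMe2 (5 mol %), 1-[2-(diphenylphosphino)ferrocenyl]ethyldicyclohexylphosphine (Josiphos, 6 mol %, enantiomer giving the 4S configuration), t-BuOMe, −72 °C; then 1 M HCl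
Reagents that add atoms: isobutylmagnesium bromide (2), CC(C)C[Mg]Br
Why: Copper-catalysed asymmetric conjugate addition of a Grignard reagent to the coumarin C3=C4 bond, in which the chiral ferrocenyl diphosphine–copper complex selects the alkene face and so sets C1′ (S).

Step 2
Reactants: 3 (4S)-5,7-dimethoxy-4-(2-methylpropyl)chroman-2-one; 4 3-(trimethylsilyl)but-3-en-2-one
Product: 6 (3S,4S)-5,7-dimethoxy-4-(2-methylpropyl)-3-(3-oxobutyl)chroman-2-one, via silyl adduct 5 (not isolated)
Conditions: LDA, THF, −78 °C; 4, −78 → −30 °C; then 1 M HCl, THF, rt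
Reagents that add atoms: 3-(trimethylsilyl)but-3-en-2-one (4), CC(=O)C(=C)[Si](C)(C)C
Why: Michael addition of the lactone lithium enolate to an α-silyl vinyl ketone (the silyl group suppresses polymerisation under aprotic conditions and is lost by acid protodesilylation), in which the isobutyl group, held pseudoaxial by the peri methoxy group, shields one face so that the C1–C2 bond forms trans to it and sets C1 (S).

Step 3
Reactants: 6 (3S,4S)-5,7-dimethoxy-4-(2-methylpropyl)-3-(3-oxobutyl)chroman-2-one
Product: 8 (6S)-3-methoxy-6-[(1S)-3-methyl-1-(2,4,6-trimethoxyphenyl)butyl]cyclohex-2-en-1-one, via phenol dione 7 (not isolated)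
Conditions: KHMDS (2.2 equiv), THF, −78 → 0 °C; then Me2SO4 (3 equiv), DMPU, 0 °C → rt
Reagents that add atoms: dimethyl sulfate, COS(=O)(=O)OC
Why: Intramolecular Claisen (Dieckmann-type) acylation: the kinetic methyl-ketone enolate (C5) attacks the aryl lactone carbonyl (C10) in a 6-exo-trig mode, which closes ring A and releases the phenoxide, and the hard electrophile Me2SO4 then O-methylates the phenoxide and the less hindered oxygen (on C4) of the dione enolate, while C1 is protected from epimerisation because the dione stays deprotonated.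

Step 4
Reactants: 8 (6S)-3-methoxy-6-[(1S)-3-methyl-1-(2,4,6-trimethoxyphenyl)butyl]cyclohex-2-en-1-one; 9 allylmagnesium bromide
Product: 11 (4S)-3-allyl-4-[(1S)-3-methyl-1-(2,4,6-trimethoxyphenyl)butyl]cyclohex-2-en-1-one, via carbinol 10 (not isolated)
Conditions: 9, THF, −78 → 0 °C; then 1 M HCl, THF, 0 °C
Reagents that add atoms: allylmagnesium bromide (9), C=CC[Mg]Br
Why: Stork–Danheiser transposition: 1,2-addition of the allyl Grignard reagent to the vinylogous ester carbonyl (C10) followed by acid-induced ionisation and loss of methanol moves the carbonyl group to C4 and leaves the allyl arm (C9, C8) on C10 without touching C1.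

Step 5
Reactants: 11 (4S)-3-allyl-4-[(1S)-3-methyl-1-(2,4,6-trimethoxyphenyl)butyl]cyclohex-2-en-1-one; 12 methyl 2-(bromomethyl)acrylate
Product: 14 (2S,3R,4S)-3-allyl-2-[2-(methoxycarbonyl)allyl]-3-methyl-4-[(1S)-3-methyl-1-(2,4,6-trimethoxyphenyl)butyl]cyclohexan-1-one, via lithium enolate 13 (not isolated)
Conditions: MeLi (2.2 equiv), CuI (1.1 equiv), Et2O, 0 °C; 11, −78 → −20 °C; then 12 (3 equiv), DMPU, THF, −78 → 0 °C
Reagents that add atoms: lithium dimethylcuprate, [Li+].C[Cu-]C; methyl 2-(bromomethyl)acrylate (12), C=C(CBr)C(=O)OC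
Why: Tandem cuprate conjugate addition and enolate alkylation (three-component coupling): methyl adds to C10 anti to the pseudoaxial C1 side chain, which sets C10 (R) with the allyl arm cis to that chain, and the regiodefined C4–C5 enolate is then alkylated through its chair-like transition state on the face opposite to both the allyl arm and the C1 side chain, which sets C5 (S) with the two arms trans.

Step 6
Reactants: 14 (2S,3R,4S)-3-allyl-2-[2-(methoxycarbonyl)allyl]-3-methyl-4-[(1S)-3-methyl-1-(2,4,6-trimethoxyphenyl)butyl]cyclohexan-1-one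
Product: 15 methyl (4aR,5S,8aS)-4a-methyl-5-[(1S)-3-methyl-1-(2,4,6-trimethoxyphenyl)butyl]-8-oxo-1,4,4a,5,6,7,8,8a-octahydronaphthalene-2-carboxylate (trans-fused keto enoate)
Conditions: second-generation Hoveyda–Grubbs catalyst (5 mol %), toluene (2 mM), 80 °C
Reagents that add atoms: none
Why: Chauvin mechanism: the ruthenium alkylidene first engages the monosubstituted C8 alkene of the allyl arm, and the new alkylidene undergoes [2+2] cycloaddition and cycloreversion with the 1,1-disubstituted acrylate alkene at C7, releasing ethene. The closest known reaction type is ring-closing metathesis of an α-substituted acrylate with a terminal alkene to a cyclohex-1-enecarboxylate. Ring B is closed as a six-membered ring by formation of the C7=C8 double bond between two arms that sit trans-diequatorial on C5 and C10 of the ring A chair. No new stereocentre is formed; the step has to preserve C5, which is epimerisable beside the C4 ketone, and the neutral aprotic conditions secure this. The selectivity needed is cyclisation over intermolecular metathesis, which is secured by high dilution, by the vicinal arms next to the quaternary C10 and by the low tendency of the acrylate alkene to homodimerise. Closure at C7=C8 is chosen because any closure onto C5 or C10 would use an axial trajectory and should give the cis-fused isomer.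

Step 7
Reactants: 15 trans-fused keto enoate
Product: 16 (1R,4S,4aR,8aS)-7-(2-hydroxypropan-2-yl)-1,4a-dimethyl-4-[(1S)-3-methyl-1-(2,4,6-trimethoxyphenyl)butyl]-1,2,3,4,4a,5,8,8a-octahydronaphthalen-1-ol
Conditions: MeLi (excess), Et2O, −78 → 0 °C; then H2O
Reagents that add atoms: methyllithium, [Li]C
Why: 1,2-Addition of methyllithium, twice to the ester and once to the C4 ketone, where the axial trajectory is blocked by the 1,3-diaxial C10 methyl group so that equatorial attack gives the axial C4 hydroxyl group (4R).

Step 8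
Reactants: 16 ene diol
Product: 17 (1R,4S,4aR,7S,8aS)-7-(2-hydroxypropan-2-yl)-1,4a-dimethyl-4-[(1S)-3-methyl-1-(2,4,6-trimethoxyphenyl)butyl]decahydronaphthalen-1-ol
Conditions: Mn(dpm)3 (10 mol %), PhSiH3, t-BuOOH, i-PrOH, rt
Reagents that add atoms: none
Why: Radical hydrogenation by metal-hydride hydrogen atom transfer: hydrogen adds first to C8 and the tertiary C7 radical, with its bulky hydroxyisopropyl group already pseudoequatorial, accepts the second hydrogen axially, which gives the thermodynamically preferred equatorial side chain (7S).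

Step 9
Reactants: 17 saturated diol
Product: 18 the 3,5-dibromo-2,4,6-trimethoxyphenyl analogue of 17
Conditions: NBS (2.1 equiv), MeCN, 0 °C, dark
Reagents that add atoms: N-bromosuccinimide, O=C1CCC(=O)N1Br
Why: Electrophilic aromatic bromination of the very electron-rich ring at its only two free positions, under conditions that leave both tertiary alcohols untouched.

Step 10
Reactants: 18 dibromide
Product: 20 tri-O-methyl ether of the target (3,5-diformyl-2,4,6-trimethoxyphenyl analogue of 17), via tetralithio species 19 (not isolated)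
Conditions: n-BuLi (6 equiv), THF, −78 °C; DMF, −78 °C → rt; then H2O
Reagents that add atoms: N,N-dimethylformamide, CN(C)C=O
Why: Double bromine–lithium exchange (each aryllithium flanked and stabilised by two methoxy groups, both alcohols masked as alkoxides) followed by formylation with DMF, a non-acidic alternative to Friedel–Crafts formylation that spares the tertiary alcohols.

Step 11
Reactants: 20 tri-O-methyl ether of the target
Product: 21 target CNP0409870.3, (1′S,1S,4R,5S,7S,10R)
Conditions: NaSEt (excess), DMF, 100 °C; then 1 M HCl, 0 °C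
Reagents that add atoms: none
Why: Nucleophilic SN2 demethylation of aryl methyl ethers by thiolate, each ether being activated by ortho or para formyl groups, under basic conditions in which the two tertiary alcohols cannot ionise.

Compound list
1 | 5,7-dimethoxycoumarin | COc1cc(OC)c2ccc(=O)oc2c1 | starting material
2 | isobutylmagnesium bromide | CC(C)C[Mg]Br | starting material
3 | (4S)-5,7-dimethoxy-4-(2-methylpropyl)chroman-2-one | CC(C)C[C@H]1CC(=O)Oc2cc(OC)cc(OC)c12 | intermediate
4 | 3-(trimethylsilyl)but-3-en-2-one | CC(=O)C(=C)[Si](C)(C)C | starting material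
5 | (3S,4S)-5,7-dimethoxy-4-(2-methylpropyl)-3-[3-oxo-2-(trimethylsilyl)butyl]chroman-2-one, mixture at the silyl-bearing carbon | CC(C)C[C@H]1[C@H](CC(C(C)=O)[Si](C)(C)C)C(=O)Oc2cc(OC)cc(OC)c12 | intermediate
6 | (3S,4S)-5,7-dimethoxy-4-(2-methylpropyl)-3-(3-oxobutyl)chroman-2-one (3,4-trans) | CC(C)C[C@H]1[C@H](CCC(C)=O)C(=O)Oc2cc(OC)cc(OC)c12 | intermediate
7 | (4S)-4-[(1S)-1-(2-hydroxy-4,6-dimethoxyphenyl)-3-methylbutyl]cyclohexane-1,3-dione (present as dipotassium salt) | CC(C)C[C@H](c1c(O)cc(OC)cc1OC)[C@@H]1CCC(=O)CC1=O | intermediate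
8 | (6S)-3-methoxy-6-[(1S)-3-methyl-1-(2,4,6-trimethoxyphenyl)butyl]cyclohex-2-en-1-one | CC(C)C[C@H](c1c(OC)cc(OC)cc1OC)[C@@H]1CCC(OC)=CC1=O | intermediate
9 | allylmagnesium bromide | C=CC[Mg]Br | starting material
10 | (6S)-1-allyl-3-methoxy-6-[(1S)-3-methyl-1-(2,4,6-trimethoxyphenyl)butyl]cyclohex-2-en-1-ol, carbinol centre undefined | CC(C)C[C@H](c1c(OC)cc(OC)cc1OC)[C@@H]1CCC(OC)=CC1(O)CC=C | intermediate
11 | (4S)-3-allyl-4-[(1S)-3-methyl-1-(2,4,6-trimethoxyphenyl)butyl]cyclohex-2-en-1-one | CC(C)C[C@H](c1c(OC)cc(OC)cc1OC)[C@@H]1CCC(=O)C=C1CC=C | intermediate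
12 | methyl 2-(bromomethyl)acrylate | C=C(CBr)C(=O)OC | starting material
13 | lithium (3R,4S)-3-allyl-3-methyl-4-[(1S)-3-methyl-1-(2,4,6-trimethoxyphenyl)butyl]cyclohex-1-en-1-olate | [Li+].CC(C)C[C@H](c1c(OC)cc(OC)cc1OC)[C@@H]1CCC([O-])=C[C@]1(C)CC=C | intermediate
14 | (2S,3R,4S)-3-allyl-2-[2-(methoxycarbonyl)allyl]-3-methyl-4-[(1S)-3-methyl-1-(2,4,6-trimethoxyphenyl)butyl]cyclohexan-1-one | CC(C)C[C@H](c1c(OC)cc(OC)cc1OC)[C@@H]1CCC(=O)[C@@H](CC(=C)C(=O)OC)[C@]1(C)CC=C | intermediate
15 | methyl (4aR,5S,8aS)-4a-methyl-5-[(1S)-3-methyl-1-(2,4,6-trimethoxyphenyl)butyl]-8-oxo-1,4,4a,5,6,7,8,8a-octahydronaphthalene-2-carboxylate | CC(C)C[C@H](c1c(OC)cc(OC)cc1OC)[C@@H]1CCC(=O)[C@H]2CC(C(=O)OC)=CC[C@]12C | intermediate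
16 | (1R,4S,4aR,8aS)-7-(2-hydroxypropan-2-yl)-1,4a-dimethyl-4-[(1S)-3-methyl-1-(2,4,6-trimethoxyphenyl)butyl]-1,2,3,4,4a,5,8,8a-octahydronaphthalen-1-ol | CC(C)C[C@H](c1c(OC)cc(OC)cc1OC)[C@@H]1CC[C@@](C)(O)[C@H]2CC(C(C)(C)O)=CC[C@]12C | intermediate
17 | (1R,4S,4aR,7S,8aS)-7-(2-hydroxypropan-2-yl)-1,4a-dimethyl-4-[(1S)-3-methyl-1-(2,4,6-trimethoxyphenyl)butyl]decahydronaphthalen-1-ol | CC(C)C[C@H](c1c(OC)cc(OC)cc1OC)[C@@H]1CC[C@@](C)(O)[C@H]2C[C@@H](C(C)(C)O)CC[C@]12C | intermediate
18 | 3,5-dibromo-2,4,6-trimethoxyphenyl analogue of 17 | CC(C)C[C@H](c1c(OC)c(Br)c(OC)c(Br)c1OC)[C@@H]1CC[C@@](C)(O)[C@H]2C[C@@H](C(C)(C)O)CC[C@]12C | intermediate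
19 | 3,5-dilithio-2,4,6-trimethoxyphenyl dilithium dialkoxide derived from 18 | CC(C)C[C@H](c1c(OC)c([Li])c(OC)c([Li])c1OC)[C@@H]1CC[C@@](C)(O[Li])[C@H]2C[C@@H](C(C)(C)O[Li])CC[C@]12C | intermediate
20 | tri-O-methyl ether of the target | CC(C)C[C@H](c1c(OC)c(C=O)c(OC)c(C=O)c1OC)[C@@H]1CC[C@@](C)(O)[C@H]2C[C@@H](C(C)(C)O)CC[C@]12C | intermediate
21 | CNP0409870.3, (1′S,1S,4R,5S,7S,10R) | CC(C)C[C@H](c1c(O)c(C=O)c(O)c(C=O)c1O)[C@@H]1CC[C@@](C)(O)[C@H]2C[C@@H](C(C)(C)O)CC[C@]12C | target

Total step count: 11. Longest linear sequence: 11 steps, from 1 to 21.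

The three steps most likely to fail:

First, step 5. The cuprate may add sluggishly next to the bulky C1 side chain. The enolate may be alkylated with poor facial selectivity, or may lose its regiochemical and configurational integrity through proton exchange with the product. The fallback sets out from 11. After the same cuprate addition, the enolate 13 is O-acylated with 2-(methoxycarbonyl)allyl chloroformate to the isolable enol carbonate F1. A decarboxylative asymmetric allylic alkylation (Pd2(dba)3, chiral Trost-type diphosphine, dioxane, rt) then forms the C5–C6 bond under neutral conditions, with the catalyst controlling the enolate face. The fallback comes back to the route at 14.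

Second, step 3. The ambident dione enolate may be methylated at the hindered oxygen on C10 or at carbon C5, and long exposure to base may erode C1. The fallback sets out from 7, isolated by an acidic quench after the Claisen stage.
- Acid-catalysed dehydration (TsOH, toluene, reflux) lets the free phenol close onto the neighbouring C10 carbonyl and should give the tricyclic vinylogous aryl ester F2, in which the tether tells the two carbonyl groups apart.
- Addition–elimination with (CH2=CHCH2)2CuLi and Me3SiCl in THF at −78 °C places the allyl arm on C10 and expels the phenoxide, giving the phenol enone F3.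
- Methylation (MeI, K2CO3, acetone) comes back to the route at 11.

Third, step 8. The second hydrogen atom may reach the C7 radical from the wrong face, or the allylic alcohol may isomerise under the radical conditions. The fallback sets out from 15 and replaces kinetic control with thermodynamic control.
- One equivalent of MeTi(OiPr)3 adds to the ketone only and gives the hydroxy enoate F4, in which C5 is no longer epimerisable.
- Hydrogenation (H2, Pd/C, EtOAc) gives the saturated ester F5 as a mixture at C7.
- NaOMe in MeOH equilibrates the mixture to the equatorial ester F6.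
- MeMgBr (excess, THF) comes back to the route at 17.

Further compounds
F1 | step 5 | (3R,4S)-3-allyl-3-methyl-4-[(1S)-3-methyl-1-(2,4,6-trimethoxyphenyl)butyl]cyclohex-1-en-1-yl 2-(methoxycarbonyl)allyl carbonate | CC(C)C[C@H](c1c(OC)cc(OC)cc1OC)[C@@H]1CCC(OC(=O)OCC(=C)C(=O)OC)=C[C@]1(C)CC=C
F2 | step 3 | (9S,9aS)-6,8-dimethoxy-9-(2-methylpropyl)-1,2,9,9a-tetrahydro-3H-xanthen-3-one | CC(C)C[C@@H]1c2c(OC)cc(OC)cc2OC2=CC(=O)CC[C@@H]12
F3 | step 3 | (4S)-3-allyl-4-[(1S)-1-(2-hydroxy-4,6-dimethoxyphenyl)-3-methylbutyl]cyclohex-2-en-1-one | CC(C)C[C@H](c1c(O)cc(OC)cc1OC)[C@@H]1CCC(=O)C=C1CC=C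
F4 | step 8 | hydroxy enoate, the C4 tertiary alcohol (4R) of 15 with the ester intact | CC(C)C[C@H](c1c(OC)cc(OC)cc1OC)[C@@H]1CC[C@@](C)(O)[C@H]2CC(C(=O)OC)=CC[C@]12C
F5 | step 8 | saturated hydroxy ester, mixture of C7 epimers | CC(C)C[C@H](c1c(OC)cc(OC)cc1OC)[C@@H]1CC[C@@](C)(O)[C@H]2CC(C(=O)OC)CC[C@]12C
F6 | step 8 | saturated hydroxy ester with the equatorial C7 ester (7S) | CC(C)C[C@H](c1c(OC)cc(OC)cc1OC)[C@@H]1CC[C@@](C)(O)[C@H]2C[C@@H](C(=O)OC)CC[C@]12C
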